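**Retrosynthetic overview**

1. Ring numbering used below: C1 = C(CH3)2, C2 = CH(OH), C3 and C4 = CH2, C5 = C(CH3)(OH), C6 = CH carrying the side chain. The cyclohexane is the only ring the route has to build; the coumarin is bought as umbelliferone.
2. Target ⇐ Mitsunobu etherification of umbelliferone with tetraol 16 ⇐ acetonide diol 15 ⇐ reduction of the 4-hydroxy ketone 14 with a bulky borohydride.
3. Key disconnection of 14: C1–C2 and C3–C4 are cut together. C2–C3 is (1-ethoxyvinyl)lithium, an acyl anion equivalent. C4–C5–C6–C1 is the open-chain epoxide/tertiary pinacol boronate 11. The ring closes in a boronate annulation (epoxide opening plus 1,2-metallate shift).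
4. Enabling feature: the oxygen-bearing ring carbons C2 and C5 stand 1,4 across the C3–C4 unit, and C2 sits next to the quaternary C1. An alkenyl boronate complex and an epoxide give exactly this 1,4-dioxygenated pattern; C1 rides on boron as the migrating group and the strained oxirane O–C5–C4 is the internal electrophile.
5. 11 ⇐ (R)-linalool: hydroboration (side-chain oxygen), SeO2 oxidation and Sharpless epoxidation (C5), anti opening with isopropenyl cuprate (C6), epoxide closure, Markovnikov hydrobromination and borylation (C1–B).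

Key step: step 9

Remark: commercial (R)-(−)-linalool is taken as enantiopure; its 1,3-diol is masked as an acetonide because organometallic steps follow, so the coumarin is attached last.

**Step 1**
Reactants: 1 (R)-(−)-linalool
Product: 3 (3R)-3,7-dimethyloct-6-ene-1,3-diol, via B-alkyl-9-borabicyclononane adduct 2 (not isolated)
Conditions: 9-BBN, THF, 0 °C to rt; then NaOH, H2O2, 0 °C
Reagents that add atoms: 9-borabicyclo[3.3.1]nonane, B1C2CCCC1CCC2 (boron kept only in 2); hydrogen peroxide, OO
Why: Anti-Markovnikov hydroboration–oxidation, in which the bulky borane takes the monosubstituted vinyl group and leaves the trisubstituted alkene, the carbinol stereocentre not being involved.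

**Step 2**
Reactants: 3 (3R)-3,7-dimethyloct-6-ene-1,3-diol
Product: 4 (4R)-2,2,4-trimethyl-4-(4-methylpent-3-en-1-yl)-1,3-dioxane
Conditions: 2,2-dimethoxypropane, PPTS (cat.), CH2Cl2, rt
Reagents that add atoms: 2,2-dimethoxypropane, COC(C)(C)OC
Why: Acid-catalysed acetal exchange (acetonide formation) locks the primary and the tertiary hydroxyl in a 1,3-dioxane that should survive the organometallic, radical and basic steps to come.

**Step 3**
Reactants: 4 (4R)-2,2,4-trimethyl-4-(4-methylpent-3-en-1-yl)-1,3-dioxane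
Product: 5 (2E)-2-methyl-5-[(4R)-2,2,4-trimethyl-1,3-dioxan-4-yl]pent-2-en-1-ol
Conditions: SeO2 (cat.), t-BuOOH, CH2Cl2, rt; then NaBH4, MeOH, 0 °C
Reagents that add atoms: selenium dioxide, O=[Se]=O (oxygen donor, regenerated); tert-butyl hydroperoxide, CC(C)(C)OO (terminal oxidant)
Why: Allylic oxidation with SeO2 (ene reaction then [2,3]-sigmatropic shift) takes the (E)-methyl group of the trisubstituted alkene and so gives the (E)-configured primary allylic alcohol, the borohydride returning any over-oxidised enal.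

**Step 4**
Reactants: 5 (2E)-2-methyl-5-[(4R)-2,2,4-trimethyl-1,3-dioxan-4-yl]pent-2-en-1-ol
Product: 6 [(2S,3S)-2-methyl-3-{2-[(4R)-2,2,4-trimethyl-1,3-dioxan-4-yl]ethyl}oxiran-2-yl]methanol
Conditions: Ti(OiPr)4, L-(+)-diethyl tartrate, t-BuOOH, 4 Å MS, CH2Cl2, −20 °C
Reagents that add atoms: tert-butyl hydroperoxide, CC(C)(C)OO
Why: Sharpless asymmetric epoxidation; with L-(+)-tartrate the (E)-2-methyl allylic alcohol should give the (2S,3S)-epoxy alcohol under reagent control, which fixes C5 directly and C6 after inversion.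

**Step 5**
Reactants: 6 [(2S,3S)-2-methyl-3-{2-[(4R)-2,2,4-trimethyl-1,3-dioxan-4-yl]ethyl}oxiran-2-yl]methanol
Product: 7 (2R,3S)-2-methyl-3-(prop-1-en-2-yl)-5-[(4R)-2,2,4-trimethyl-1,3-dioxan-4-yl]pentane-1,2-diol
Conditions: isopropenylmagnesium bromide (excess), CuI (cat.), THF, −30 °C to 0 °C
Reagents that add atoms: isopropenylmagnesium bromide, CC(=C)[Mg]Br
Why: Copper-catalysed Grignard opening of a 2,3-epoxy alcohol at its less substituted carbon (the other one is quaternary); SN2 inversion sets C6 anti to the retained C5–O bond, which is the trans relation of the C5 hydroxyl and the side chain in the target.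

**Step 6**
Reactants: 7 (2R,3S)-2-methyl-3-(prop-1-en-2-yl)-5-[(4R)-2,2,4-trimethyl-1,3-dioxan-4-yl]pentane-1,2-diol
Product: 9 (4R)-2,2,4-trimethyl-4-{(3S)-4-methyl-3-[(2R)-2-methyloxiran-2-yl]pent-4-en-1-yl}-1,3-dioxane, via primary tosylate 8 (not isolated)
Conditions: NaH, N-tosylimidazole, THF, 0 °C to rt
Reagents that add atoms: 1-(p-toluenesulfonyl)imidazole, Cc1ccc(cc1)S(=O)(=O)n1ccnc1 (tosyl group kept only in 8)
Why: Selective sulfonylation of the primary hydroxyl and intramolecular Williamson etherification by the tertiary alkoxide (3-exo-tet) give the terminal epoxide without breaking a bond at C5 or C6, so both stereocentres are kept.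

**Step 7**
Reactants: 9 (4R)-2,2,4-trimethyl-4-{(3S)-4-methyl-3-[(2R)-2-methyloxiran-2-yl]pent-4-en-1-yl}-1,3-dioxane
Product: 10 (4R)-4-{(3R)-4-bromo-4-methyl-3-[(2R)-2-methyloxiran-2-yl]pentyl}-2,2,4-trimethyl-1,3-dioxane
Conditions: Co(acac)2, TsBr, t-BuOOH, Et3SiH, n-PrOH, rt
Reagents that add atoms: p-toluenesulfonyl bromide, Cc1ccc(cc1)S(=O)(=O)Br
Why: Cobalt-hydride hydrogen-atom-transfer hydrobromination (Mukaiyama-type radical hydrofunctionalisation): H• adds to the CH2 end of the 1,1-disubstituted alkene and the tertiary radical takes bromine from TsBr, giving the Markovnikov bromide under near-neutral conditions that should spare epoxide and acetal.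

**Step 8**
Reactants: 10 (4R)-4-{(3R)-4-bromo-4-methyl-3-[(2R)-2-methyloxiran-2-yl]pentyl}-2,2,4-trimethyl-1,3-dioxane
Product: 11 4,4,5,5-tetramethyl-2-{(3S)-2-methyl-3-[(2R)-2-methyloxiran-2-yl]-5-[(4R)-2,2,4-trimethyl-1,3-dioxan-4-yl]pentan-2-yl}-1,3,2-dioxaborolane
Conditions: NiBr2·diglyme (cat.), 2,6-bis(4-isopropyl-4,5-dihydrooxazol-2-yl)pyridine (cat.), B2pin2, KOEt, i-Pr2O/DMA, rt
Reagents that add atoms: bis(pinacolato)diboron, CC1(C)OB(OC1(C)C)B1OC(C)(C)C(C)(C)O1
Why: Nickel-catalysed Miyaura-type borylation of an unactivated tertiary alkyl bromide through the tertiary radical; the boron-bearing carbon (C1) is not stereogenic and C5 and C6 are not touched.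

**Step 9**
Reactants: 11 4,4,5,5-tetramethyl-2-{(3S)-2-methyl-3-[(2R)-2-methyloxiran-2-yl]-5-[(4R)-2,2,4-trimethyl-1,3-dioxan-4-yl]pentan-2-yl}-1,3,2-dioxaborolane
Product: 14 (3S,4S)-4-hydroxy-2,2,4-trimethyl-3-{2-[(4R)-2,2,4-trimethyl-1,3-dioxan-4-yl]ethyl}cyclohexan-1-one, via lithium ethoxyvinyl boronate complex 12 (not isolated), via ring-contracted ethoxy boronate 13 (not isolated)
Conditions: ethyl vinyl ether, t-BuLi, THF, −78 °C to 0 °C; then 11, −78 °C to 40 °C; then NaOH, H2O2, 0 °C to rt
Reagents that add atoms: ethyl vinyl ether, C=COCC (used as (1-ethoxyvinyl)lithium, [Li]C(=C)OCC); tert-butyllithium, [Li]C(C)(C)C (lithium kept only in 12 and 13); hydrogen peroxide, OO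
Why: Proposed new method: (1-ethoxyvinyl)lithium adds to the tertiary pinacol boronate to give complex 12; its electron-rich enol ether terminus (becoming C3) then opens the tethered 2,2-disubstituted epoxide at the CH2 carbon (C4) by SN2 attack, and the oxocarbenium character that develops at the boron-bound carbon (C2) triggers 1,2-migration of the tertiary alkyl group (C1) from boron to C2, so that C3–C4 and C1–C2 form in one cascade, after which oxidation of the α-ethoxy boronate 13 unveils the C2 ketone. The closest known reaction types are the electrophile-induced 1,2-metallate rearrangement of alkenyl boronate complexes (Zweifel-type couplings and the ketone synthesis from boronic esters and lithiated enol ethers) and the coupling of lithium vinylborates with epoxides to 1,4-dioxygenated products; new is that the epoxide is tethered to the migrating group, which turns the coupling into an annulation. The cyclohexane closes through a seven-membered boracycle (endo opening of the epoxide, 7-endo-tet, since the exo carbon is quaternary and cannot undergo SN2) that contracts to the carbocycle in the 1,2-shift, driven by release of the oxirane strain. No new stereocentre remains (C2 leaves as a carbonyl), and C5 and C6 come through unchanged because neither the C5–O bond nor any bond at C6 is broken. The step needs attack of the enol ether carbon at the epoxide CH2 and migration of carbon rather than of a pinacolate oxygen; the first is secured by the SN2 bias of the 2,2-disubstituted epoxide and the high nucleophilicity of the alkoxyvinyl boronate, the second by the tertiary alkyl group being the only carbon ligand on boron that can migrate.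

**Step 10**
Reactants: 14 (3S,4S)-4-hydroxy-2,2,4-trimethyl-3-{2-[(4R)-2,2,4-trimethyl-1,3-dioxan-4-yl]ethyl}cyclohexan-1-one
Product: 15 (1S,2S,4R)-1,3,3-trimethyl-2-{2-[(4R)-2,2,4-trimethyl-1,3-dioxan-4-yl]ethyl}cyclohexane-1,4-diol
Conditions: LiBH(s-Bu)3 (L-Selectride), THF, −78 °C; then NaOH, H2O2
Reagents that add atoms: none
Why: Ketone reduction with a bulky trialkylborohydride; equatorial hydride delivery in the chair that keeps the C6 side chain equatorial (the other chair places the side chain axial over the carbonyl and is hindered for both trajectories) should give the axial C2 alcohol, cis to the C5 hydroxyl and trans to the side chain, as is usual for 2,2-dimethylcyclohexanones of the 3-oxo-4,4-dimethyl terpenoid type.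

**Step 11**
Reactants: 15 (1S,2S,4R)-1,3,3-trimethyl-2-{2-[(4R)-2,2,4-trimethyl-1,3-dioxan-4-yl]ethyl}cyclohexane-1,4-diol
Product: 16 (1S,2S,4R)-2-[(3R)-3,5-dihydroxy-3-methylpentyl]-1,3,3-trimethylcyclohexane-1,4-diol
Conditions: PPTS (cat.), MeOH, rt
Reagents that add atoms: none
Why: Mild acid-catalysed transacetalisation removes the acetonide without ionising the tertiary alcohols, and no stereocentre is involved.

**Step 12**
Reactants: 16 (1S,2S,4R)-2-[(3R)-3,5-dihydroxy-3-methylpentyl]-1,3,3-trimethylcyclohexane-1,4-diol; 17 umbelliferone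
Product: 18 7-{[(3R)-5-[(1S,2S,5R)-2,5-dihydroxy-2,6,6-trimethylcyclohexyl]-3-hydroxy-3-methylpentyl]oxy}-2H-chromen-2-one (target)
Conditions: PPh3, DIAD, THF, 0 °C to rt
Reagents that add atoms: none
Why: Mitsunobu etherification of the phenol with the only primary hydroxyl of the tetraol; the hindered secondary and the two tertiary hydroxyls should not be activated, and no stereocentre is touched.

**Compound list**

1 | (R)-(−)-linalool, (3R)-3,7-dimethylocta-1,6-dien-3-ol | CC(C)=CCC[C@@](C)(O)C=C | starting material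
2 | B-[(3S)-3-hydroxy-3,7-dimethyloct-6-en-1-yl]-9-borabicyclo[3.3.1]nonane (same spatial arrangement as 1; descriptor changes by priority only) | CC(C)=CCC[C@@](C)(O)CCB1C2CCCC1CCC2 | intermediate (not isolated)
3 | (3R)-3,7-dimethyloct-6-ene-1,3-diol | CC(C)=CCC[C@@](C)(O)CCO | intermediate
4 | (4R)-2,2,4-trimethyl-4-(4-methylpent-3-en-1-yl)-1,3-dioxane | CC(C)=CCC[C@@]1(C)OC(C)(C)OCC1 | intermediate
5 | (2E)-2-methyl-5-[(4R)-2,2,4-trimethyl-1,3-dioxan-4-yl]pent-2-en-1-ol | OC/C(C)=C/CC[C@@]1(C)OC(C)(C)OCC1 | intermediate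
6 | [(2S,3S)-2-methyl-3-{2-[(4R)-2,2,4-trimethyl-1,3-dioxan-4-yl]ethyl}oxiran-2-yl]methanol | OC[C@]1(C)O[C@H]1CC[C@@]2(C)OC(C)(C)OCC2 | intermediate
7 | (2R,3S)-2-methyl-3-(prop-1-en-2-yl)-5-[(4R)-2,2,4-trimethyl-1,3-dioxan-4-yl]pentane-1,2-diol | OC[C@](C)(O)[C@H](C(C)=C)CC[C@@]1(C)OC(C)(C)OCC1 | intermediate
8 | (2R,3S)-2-hydroxy-2-methyl-3-(prop-1-en-2-yl)-5-[(4R)-2,2,4-trimethyl-1,3-dioxan-4-yl]pentyl 4-methylbenzenesulfonate | Cc1ccc(cc1)S(=O)(=O)OC[C@](C)(O)[C@H](C(C)=C)CC[C@@]2(C)OC(C)(C)OCC2 | intermediate (not isolated)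
9 | (4R)-2,2,4-trimethyl-4-{(3S)-4-methyl-3-[(2R)-2-methyloxiran-2-yl]pent-4-en-1-yl}-1,3-dioxane | C[C@]1(CO1)[C@H](C(C)=C)CC[C@@]2(C)OC(C)(C)OCC2 | intermediate
10 | (4R)-4-{(3R)-4-bromo-4-methyl-3-[(2R)-2-methyloxiran-2-yl]pentyl}-2,2,4-trimethyl-1,3-dioxane | C[C@]1(CO1)[C@H](C(C)(C)Br)CC[C@@]2(C)OC(C)(C)OCC2 | intermediate
11 | 4,4,5,5-tetramethyl-2-{(3S)-2-methyl-3-[(2R)-2-methyloxiran-2-yl]-5-[(4R)-2,2,4-trimethyl-1,3-dioxan-4-yl]pentan-2-yl}-1,3,2-dioxaborolane | C[C@]1(CO1)[C@H](C(C)(C)B3OC(C)(C)C(C)(C)O3)CC[C@@]2(C)OC(C)(C)OCC2 | intermediate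
12 | lithium boronate complex of 11 (tetracoordinate boron carrying the pinacolate, the tertiary alkyl group and a 1-ethoxyvinyl group; stereocentres as in 11) | [Li+].C[C@]1(CO1)[C@H](C(C)(C)[B-]3(C(=C)OCC)OC(C)(C)C(C)(C)O3)CC[C@@]2(C)OC(C)(C)OCC2 | intermediate (not isolated)
13 | lithium (1S,2S)-4-ethoxy-1,3,3-trimethyl-4-(4,4,5,5-tetramethyl-1,3,2-dioxaborolan-2-yl)-2-{2-[(4R)-2,2,4-trimethyl-1,3-dioxan-4-yl]ethyl}cyclohexan-1-olate (configuration at the ethoxy/boryl carbon not defined) | [Li+].CC1(C)C(OCC)(B2OC(C)(C)C(C)(C)O2)CC[C@](C)([O-])[C@H]1CC[C@@]3(C)OC(C)(C)OCC3 | intermediate (not isolated)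
14 | (3S,4S)-4-hydroxy-2,2,4-trimethyl-3-{2-[(4R)-2,2,4-trimethyl-1,3-dioxan-4-yl]ethyl}cyclohexan-1-one | CC1(C)C(=O)CC[C@](C)(O)[C@H]1CC[C@@]2(C)OC(C)(C)OCC2 | intermediate
15 | (1S,2S,4R)-1,3,3-trimethyl-2-{2-[(4R)-2,2,4-trimethyl-1,3-dioxan-4-yl]ethyl}cyclohexane-1,4-diol | CC1(C)[C@H](O)CC[C@](C)(O)[C@H]1CC[C@@]2(C)OC(C)(C)OCC2 | intermediate
16 | (1S,2S,4R)-2-[(3R)-3,5-dihydroxy-3-methylpentyl]-1,3,3-trimethylcyclohexane-1,4-diol | CC1(C)[C@H](O)CC[C@](C)(O)[C@H]1CC[C@@](C)(O)CCO | intermediate
17 | umbelliferone, 7-hydroxy-2H-chromen-2-one | O=c1ccc2ccc(O)cc2o1 | starting material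
18 | 7-{[(3R)-5-[(1S,2S,5R)-2,5-dihydroxy-2,6,6-trimethylcyclohexyl]-3-hydroxy-3-methylpentyl]oxy}-2H-chromen-2-one | CC1(C)[C@H](O)CC[C@](C)(O)[C@H]1CC[C@@](C)(O)CCOc1ccc2ccc(=O)oc2c1 | target

**Step count and risks**

Total step count: 12. Longest linear sequence: 12 steps from (R)-linalool; umbelliferone enters in the last step.

Steps most likely to fail:

1. Step 9 (proposed boronate annulation). The ring-closing attack of the alkoxyvinyl boronate on the epoxide may be slower than decomposition of the boronate complex, or the freed alkoxide may add to the oxocarbenium centre before the 1,2-shift.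

2. Step 8 (nickel-catalysed borylation). Base-induced loss of HBr from the hindered tertiary bromide, or opening of the neighbouring epoxide by nickel or boryl species, may outrun C–B bond formation. The fallback uses a C–O instead of a C–Br radical precursor; it sets out from alkene 9 (so it also replaces step 7) and comes back at boronate 11. Mukaiyama hydration (Mn(dpm)3, PhSiH3, O2, i-PrOH, rt) should give the tertiary alcohol (3S)-2-methyl-3-[(2R)-2-methyloxiran-2-yl]-5-[(4R)-2,2,4-trimethyl-1,3-dioxan-4-yl]pentan-2-ol F1. Methyl chlorooxoacetate (pyridine, DMAP, CH2Cl2) converts it into methyl (3S)-2-methyl-3-[(2R)-2-methyloxiran-2-yl]-5-[(4R)-2,2,4-trimethyl-1,3-dioxan-4-yl]pentan-2-yl oxalate F2. Radical deoxygenative borylation of this oxalate with bis(catecholato)diboron under blue light in DMF, followed by exchange with pinacol and Et3N, should give 11.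

3. Step 10 (ketone reduction). Hydride delivery may show poor facial selectivity if the ketone reacts through the chair with the side chain axial. The fallback replaces hydride addition by a hydroxyl-directed epoxidation whose outcome does not depend on the ring conformation; it sets out from ketone 14 and comes back at diol 15. KN(SiMe3)2 and PhNTf2 (THF, −78 °C) should give (4S,5S)-4-hydroxy-4,6,6-trimethyl-5-{2-[(4R)-2,2,4-trimethyl-1,3-dioxan-4-yl]ethyl}cyclohex-1-en-1-yl trifluoromethanesulfonate F3, since enolisation is possible only towards C3. Reduction with Pd(OAc)2, PPh3, HCO2H and n-Bu3N (DMF, 60 °C) should give (1S,6S)-1,5,5-trimethyl-6-{2-[(4R)-2,2,4-trimethyl-1,3-dioxan-4-yl]ethyl}cyclohex-3-en-1-ol F4. VO(acac)2 and t-BuOOH (CH2Cl2, rt) should epoxidise the C2=C3 bond on the face of the homoallylic C5 hydroxyl to give (1R,3S,4S,6S)-3,5,5-trimethyl-4-{2-[(4R)-2,2,4-trimethyl-1,3-dioxan-4-yl]ethyl}-7-oxabicyclo[4.1.0]heptan-3-ol F5, with the oxirane oxygen syn to the hydroxyl. LiAlH4 (THF, 0 °C to reflux) should open the epoxide at the less hindered C3 (trans-diaxial opening) and keep the C2–O bond, giving 15.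

**Further compounds**

F1 | step 8 | (3S)-2-methyl-3-[(2R)-2-methyloxiran-2-yl]-5-[(4R)-2,2,4-trimethyl-1,3-dioxan-4-yl]pentan-2-ol | C[C@]1(CO1)[C@H](C(C)(C)O)CC[C@@]2(C)OC(C)(C)OCC2
F2 | step 8 | methyl (3S)-2-methyl-3-[(2R)-2-methyloxiran-2-yl]-5-[(4R)-2,2,4-trimethyl-1,3-dioxan-4-yl]pentan-2-yl oxalate | C[C@]1(CO1)[C@H](C(C)(C)OC(=O)C(=O)OC)CC[C@@]2(C)OC(C)(C)OCC2
F3 | step 10 | (4S,5S)-4-hydroxy-4,6,6-trimethyl-5-{2-[(4R)-2,2,4-trimethyl-1,3-dioxan-4-yl]ethyl}cyclohex-1-en-1-yl trifluoromethanesulfonate | CC1(C)C(OS(=O)(=O)C(F)(F)F)=CC[C@](C)(O)[C@H]1CC[C@@]2(C)OC(C)(C)OCC2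
F4 | step 10 | (1S,6S)-1,5,5-trimethyl-6-{2-[(4R)-2,2,4-trimethyl-1,3-dioxan-4-yl]ethyl}cyclohex-3-en-1-ol | CC1(C)C=CC[C@](C)(O)[C@H]1CC[C@@]2(C)OC(C)(C)OCC2
F5 | step 10 | (1R,3S,4S,6S)-3,5,5-trimethyl-4-{2-[(4R)-2,2,4-trimethyl-1,3-dioxan-4-yl]ethyl}-7-oxabicyclo[4.1.0]heptan-3-ol (oxirane oxygen syn to the hydroxyl) | CC1(C)[C@@H]2O[C@@H]2C[C@](C)(O)[C@H]1CC[C@@]3(C)OC(C)(C)OCC3
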